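Irisoquin's quinone ring is disconnected at C3–C4 and C1–C2. C4, C5 (OMe), C6 (H) and C1 are taken from 3-methoxycyclobutenedione, C2 (O) and C3 (octadecyl) from a 2-lithio tert-butyl enol ether. The key step exploits the 1,4-dioxygenated six-membered carbocycle whose C1 and C2 are both oxygen-bearing: on heating, the 4-alkenyl-4-hydroxycyclobutenone adduct opens to a dienylketene and recloses by 6π electrocyclisation, forging C1–C2 and delivering the fully substituted hydroquinone in one operation. The precursor is a cyclobutenone carbinol bearing the C5 methoxy group and an (E)-tert-butyl enol ether with the C18 chain on its inner carbon. Oxidation and acidolysis of the tert-butyl ether finish the route.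

Key step: step 6

Atom numbering used for the target: C1 (C=O), C2 (C–OH), C3 (C–C18H37), C4 (C=O), C5 (C–OMe), C6 (C–H).

Assumption: the alkenyllithium attacks dione 3 at the ketone-type carbonyl flanked by the methoxy-bearing carbon, the usual site for 3-alkoxycyclobutenediones, and leaves the vinylogous ester carbonyl intact.

Step 1
Reactants: 1 dimethyl squarate
Product: 3 3-methoxycyclobut-3-ene-1,2-dione, via 4-hydroxy-2,3-dimethoxycyclobut-2-en-1-one 2 (not isolated)
Conditions: LiAlH(OtBu)3, THF, −78 °C; then conc. HCl, CH2Cl2, 0 °C to rt
Reagents that add atoms: water, O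
Why: The bulky hydride should reduce only one carbonyl, and acid then ionises the new carbinol, water captures the methoxy-stabilised cation and methanol is lost to unveil the dione (carbonyl mono-reduction followed by acid-catalysed hydrolytic 1,3-transposition).

Step 2
Reactants: 4 trichloroethylene
Product: 6 (E)-1-tert-butoxy-1,2-dichloroethene, via dichloroacetylene 5 (not isolated)
Conditions: KOtBu, THF, −78 °C to rt, under argon (5 is generated and consumed in solution only)
Reagents that add atoms: potassium tert-butoxide, CC(C)(C)[O-].[K+]
Why: Base-induced dehydrochlorination should give dichloroacetylene, to which tert-butoxide adds in anti fashion with protonation by the tert-butanol formed, giving the (E)-dichlorovinyl ether (elimination then nucleophilic addition to a haloalkyne).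

Step 3
Reactants: 6 (E)-1-tert-butoxy-1,2-dichloroethene; 7 1-iodooctadecane
Product: 10 1-tert-butoxyicos-1-yne, via 1-tert-butoxy-2-chloroethyne 8 (not isolated), via lithium tert-butoxyacetylide 9 (not isolated)
Conditions: n-BuLi (2.2 equiv), THF, −78 to −40 °C; then 7, DMPU, −78 °C to rt; work-up and chromatography (Et3N-deactivated silica) below 30 °C
Reagents that add atoms: none
Why: Deprotonation with loss of LiCl gives the chloro ynol ether, chlorine–lithium exchange gives the lithium alkoxyacetylide, and SN2 alkylation by the primary iodide in the dipolar cosolvent should give the internal ynol ether (dichlorovinyl ether to ynol ether synthesis with in situ alkylation).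

Step 4
Reactants: 10 1-tert-butoxyicos-1-yne
Product: 12 (E)-1-tert-butoxy-2-iodoicos-1-ene, via alkenylzirconocene chloride Cp2Zr(Cl)[C(C18H37)=CH(OtBu)] 11 (not isolated)
Conditions: Cp2Zr(H)Cl, THF, rt, dark; then I2 (1.0 equiv), THF, −78 to 0 °C; aq. Na2S2O3/NaHCO3
Reagents that add atoms: iodine, II
Why: Syn hydrozirconation should place zirconium on C2, the electron-rich carbon remote from the bulky tert-butoxy group, and iodinolysis of the C–Zr bond with retention fixes iodine trans to the tert-butoxy group (hydrozirconation–iodination).

Step 5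
Reactants: 12 (E)-1-tert-butoxy-2-iodoicos-1-ene; 3 3-methoxycyclobut-3-ene-1,2-dione
Product: 14 4-[(E)-1-tert-butoxyicos-1-en-2-yl]-4-hydroxy-3-methoxycyclobut-2-en-1-one (racemic), via (Z)-1-tert-butoxyicos-1-en-2-yllithium 13 (not isolated)
Conditions: t-BuLi (2.0 equiv), Et2O, −78 °C; then cannulated into 3, THF, −78 °C; aq. NH4Cl
Reagents that add atoms: none
Why: Iodine–lithium exchange with retention of alkene geometry at −78 °C should outpace β-elimination, and the alkenyllithium adds 1,2 to the more electrophilic ketone-type carbonyl of 3 to form the C3–C4 bond, the new carbinol centre being racemic and erased in step 6 (halogen–metal exchange then carbonyl addition).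

Step 6
Reactants: 14 4-[(E)-1-tert-butoxyicos-1-en-2-yl]-4-hydroxy-3-methoxycyclobut-2-en-1-one
Product: 17 2-tert-butoxy-5-methoxy-3-octadecylbenzene-1,4-diol, via (3Z,5E)-6-tert-butoxy-4-hydroxy-3-methoxy-5-octadecylhexa-1,3,5-trien-1-one 15 (not isolated), via 6-tert-butoxy-4-hydroxy-3-methoxy-5-octadecylcyclohexa-2,4-dien-1-one 16 (not isolated)
Conditions: degassed toluene (about 0.02 M), 110 °C, argon; concentrated and used crude
Reagents that add atoms: none
Why: Heating should cleave the strained bond between the carbonyl carbon and the carbinol carbon of 14 in a conrotatory 4π electrocyclic opening in which the hydroxyl donor turns outward and the alkenyl group inward, giving the (Z)-dienylketene 15 with the ketene carbon held next to the enol ether terminus. A thermal disrotatory 6π electrocyclisation then joins the ketene carbon (target C1) to the tert-butoxy-bearing alkene carbon (target C2), closing the six-membered carbocycle as dienone 16, which enolises to the aromatic hydroquinone 17. The closest known reaction type is the thermal ring expansion of 4-alkenyl-4-hydroxycyclobutenones to hydroquinones (Moore rearrangement). No stereocentre persists, because the carbinol centre of 14 and the transient sp3 centre of 16 both become sp2 carbons. The selectivity needed is torquoselectivity in the ring opening, which the outward preference of the hydroxyl secures, while the substitution pattern was already locked by the site of carbonyl addition in step 5. The E enol ether puts hydrogen, not the tert-butoxy group, on the inside of the closing triene, and an alkene terminus offers no five-membered alternative.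

Step 7
Reactants: 17 2-tert-butoxy-5-methoxy-3-octadecylbenzene-1,4-diol
Product: 18 2-tert-butoxy-5-methoxy-3-octadecylcyclohexa-2,5-diene-1,4-dione
Conditions: Ag2O, MgSO4, Et2O, rt
Reagents that add atoms: none
Why: Electron-rich hydroquinones should be dehydrogenated cleanly to 1,4-benzoquinones by Ag2O under neutral conditions that leave the tert-butyl and methyl ethers untouched (hydroquinone oxidation).

Step 8
Reactants: 18 2-tert-butoxy-5-methoxy-3-octadecylcyclohexa-2,5-diene-1,4-dione
Product: 19 irisoquin (2-hydroxy-5-methoxy-3-octadecylcyclohexa-2,5-diene-1,4-dione)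
Conditions: CF3CO2H, CH2Cl2, 0 °C to rt
Reagents that add atoms: none
Why: The tert-butoxy group is a vinylogous tert-butyl ester that should ionise in CF3CO2H and lose isobutene, whereas the vinylogous methyl ester at C5 is inert to anhydrous acid (acidolytic tert-butyl ether cleavage).

Compound list
1 | dimethyl squarate (3,4-dimethoxycyclobut-3-ene-1,2-dione) | COC1=C(OC)C(=O)C1=O | starting material
2 | 4-hydroxy-2,3-dimethoxycyclobut-2-en-1-one (racemic) | COC1=C(OC)C(O)C1=O | intermediate
3 | 3-methoxycyclobut-3-ene-1,2-dione | COC1=CC(=O)C1=O | intermediate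
4 | trichloroethylene | ClC=C(Cl)Cl | starting material
5 | dichloroacetylene | ClC#CCl | intermediate
6 | (E)-1-tert-butoxy-1,2-dichloroethene | CC(C)(C)O/C(Cl)=C\Cl | intermediate
7 | 1-iodooctadecane | CCCCCCCCCCCCCCCCCCI | starting material
8 | 1-tert-butoxy-2-chloroethyne | CC(C)(C)OC#CCl | intermediate
9 | lithium tert-butoxyacetylide | CC(C)(C)OC#C[Li] | intermediate
10 | 1-tert-butoxyicos-1-yne | CCCCCCCCCCCCCCCCCCC#COC(C)(C)C | intermediate
11 | chloro[(E)-1-tert-butoxyicos-1-en-2-yl]zirconocene, Cp2Zr(Cl)[C(C18H37)=CH(OtBu)], Zr trans to OtBu (cyclopentadienyl ligands drawn σ-bonded) | CCCCCCCCCCCCCCCCCC/C(=C\OC(C)(C)C)[Zr](Cl)(C1C=CC=C1)C1C=CC=C1 | intermediate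
12 | (E)-1-tert-butoxy-2-iodoicos-1-ene, I trans to OtBu | CCCCCCCCCCCCCCCCCC/C(I)=C\OC(C)(C)C | intermediate
13 | (Z)-1-tert-butoxyicos-1-en-2-yllithium, Li trans to OtBu (geometry retained; descriptor changes because Li ranks below carbon) | CCCCCCCCCCCCCCCCCC/C([Li])=C\OC(C)(C)C | intermediate
14 | 4-[(E)-1-tert-butoxyicos-1-en-2-yl]-4-hydroxy-3-methoxycyclobut-2-en-1-one (racemic carbinol) | CCCCCCCCCCCCCCCCCC/C(=C\OC(C)(C)C)C1(O)C(OC)=CC1=O | intermediate
15 | (3Z,5E)-6-tert-butoxy-4-hydroxy-3-methoxy-5-octadecylhexa-1,3,5-trien-1-one (dienylketene) | O=C=C/C(OC)=C(O)\C(CCCCCCCCCCCCCCCCCC)=C\OC(C)(C)C | intermediate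
16 | 6-tert-butoxy-4-hydroxy-3-methoxy-5-octadecylcyclohexa-2,4-dien-1-one (racemic) | O=C1C=C(OC)C(O)=C(CCCCCCCCCCCCCCCCCC)C1OC(C)(C)C | intermediate
17 | 2-tert-butoxy-5-methoxy-3-octadecylbenzene-1,4-diol | CCCCCCCCCCCCCCCCCCc1c(OC(C)(C)C)c(O)cc(OC)c1O | intermediate
18 | 2-tert-butoxy-5-methoxy-3-octadecylcyclohexa-2,5-diene-1,4-dione | CCCCCCCCCCCCCCCCCCC1=C(OC(C)(C)C)C(=O)C=C(OC)C1=O | intermediate
19 | irisoquin, 2-hydroxy-5-methoxy-3-octadecylcyclohexa-2,5-diene-1,4-dione (no stereocentre) | CCCCCCCCCCCCCCCCCCC1=C(O)C(=O)C=C(OC)C1=O | target

Total step count: 8. Longest linear sequence: 7 steps (4 to 19 through steps 2 to 8); step 1 is a one-step branch.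

Steps most likely to fail

Step 6. What may go wrong is intermolecular capture of the ketene by the free tertiary hydroxyl at practical concentrations, and oxidative condensation of the electron-rich free hydroquinone during heating. The fallback sets out from 14 and masks the carbinol before the cascade. Silylation (Me3SiCl, Et3N, CH2Cl2) should give 4-[(E)-1-tert-butoxyicos-1-en-2-yl]-3-methoxy-4-(trimethylsilyloxy)cyclobut-2-en-1-one F1. Heating F1 in toluene should deliver, through the same ring opening and ring closure, the air-stable monosilylated hydroquinone 2-tert-butoxy-5-methoxy-3-octadecyl-4-(trimethylsilyloxy)phenol F2. Desilylation with Bu4NF and oxidation with Ag2O in the same flask returns to the route at 18.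

Step 5. What may go wrong is β-elimination of lithium tert-butoxide from the alkenyllithium, in which Li and OtBu are trans, before it is trapped; the strongly basic reagent may also deprotonate or add in conjugate fashion at the unsubstituted ring carbon of the dione. The fallback sets out from 10 and avoids both the iodide and the lithium reagent. Hydrozirconation as in step 4 gives 11, which is transmetalated with Me2Zn (toluene/CH2Cl2, −65 °C) to methyl[(E)-1-tert-butoxyicos-1-en-2-yl]zinc F3. This non-basic alkenylzinc is added to dione 3 (−65 to 0 °C), returning to the route at 14.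

Step 4. What may go wrong is incomplete regiocontrol of the hydrozirconation on an internal ynol ether, or protonolysis of the alkenylzirconium and acid-induced decomposition of the iodo enol ether during iodination and work-up. The fallback sets out from 10 and replaces zirconium by boron. Hydroboration with catecholborane, catalysed by dicyclohexylborane (THF, rt), should place boron on C2 to give 2-[(Z)-1-tert-butoxyicos-1-en-2-yl]-1,3,2-benzodioxaborole F4 (boron trans to OtBu). Hydrolysis with water gives [(Z)-1-tert-butoxyicos-1-en-2-yl]boronic acid F5. Iododeboronation with N-iodosuccinimide (MeCN, dark, rt), which proceeds with retention, returns to the route at 12.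

Further compounds
F1 | step 6 | 4-[(E)-1-tert-butoxyicos-1-en-2-yl]-3-methoxy-4-(trimethylsilyloxy)cyclobut-2-en-1-one (racemic) | CCCCCCCCCCCCCCCCCC/C(=C\OC(C)(C)C)C1(O[Si](C)(C)C)C(OC)=CC1=O
F2 | step 6 | 2-tert-butoxy-5-methoxy-3-octadecyl-4-(trimethylsilyloxy)phenol | CCCCCCCCCCCCCCCCCCc1c(OC(C)(C)C)c(O)cc(OC)c1O[Si](C)(C)C
F3 | step 5 | methyl[(E)-1-tert-butoxyicos-1-en-2-yl]zinc | CCCCCCCCCCCCCCCCCC/C(=C\OC(C)(C)C)[Zn]C
F4 | step 4 | 2-[(Z)-1-tert-butoxyicos-1-en-2-yl]-1,3,2-benzodioxaborole | CCCCCCCCCCCCCCCCCC/C(=C\OC(C)(C)C)B1Oc2ccccc2O1
F5 | step 4 | [(Z)-1-tert-butoxyicos-1-en-2-yl]boronic acid | CCCCCCCCCCCCCCCCCC/C(=C\OC(C)(C)C)B(O)O
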